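The earlier runs and the new flask are simulated for substances that don't exist; the scatter is artificial.

Twice the charge at −5 °C took isomer per target at the end from 0.164 on Tuesday's run to 0.290 on Wednesday's, a logarithmic slope of 0.822, so I took that ratio to follow a concentration to about the first power.

| flask | starting material | reagent | temperature | remark | time |
|---|---|---|---|---|---|
| Tuesday's | 23 mM | 1.2 equiv | −5 °C | run made earlier |  |
| Saturday's | 12 mM | 1.2 equiv | 6 °C | run made earlier |  |
| Wednesday's | 46 mM | 1.2 equiv | −5 °C | run made earlier |  |
| ochre | 23 mM | 1.20 equiv | 0 °C | everything together at the start | 3.0 h |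
| amber | 23 mM | 1.20 equiv (in portions, 3, over 2.5 h) | 0 °C | first portion at the start, last at 2.5 h | 3.0 h |
| violet | 23 mM (fed, over 2.5 h) | 1.20 equiv |  | the addition at −30 °C, then warmed to 0 °C; the feed brings no volume worth counting | 3.0 h |
| grey | 23 mM (fed, over 2.5 h) | 1.20 equiv | 0 °C | all else is in the flask from the start; the feed brings no volume worth counting | 3.0 h |

- Tuesday's (time / h: target / %, isomer of the product / %): 0.667: 41.6, 8.8; 1.33: 62.1, 11.8; 2.00: 74.9, 12.5; 2.50: 78.9, 12.7; 3.00: 81.5, 13.4
- Saturday's (time / h: target / %, isomer of the product / %): 0.250: 51.6, 4.8; 0.833: 84.0, 6.6; 1.33: 89.0, 5.8; 2.00: 91.5, 7.2; 3.00: 92.8, 7.3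
- Wednesday's (time / h: target / %, isomer of the product / %): 0.250: 18.4, 9.2; 0.417: 29.5, 13.1; 0.833: 46.6, 17.4; 1.50: 61.7, 20.9; 3.00: 74.4, 21.6

(standard deviation of a reading: 0.5 percentage points)

- what was read earlier has a scatter of 0.5 percentage points, one standard deviation
- a reading or a percentage of target counts all its forms, free or not

- the flask with the highest share of target in target plus isomer of the product ("all alike" if they lie within 1.5 percentage points) (ochre / amber / violet / grey / all alike)
- share of target in target plus isomer of the product at the end, ochre
- share of target in target plus isomer of the product at the end, amber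
- share of target in target plus isomer of the product at the end, violet
- share of target in target plus isomer of the product at the end, grey

In these batches c_reagent falls along with c_starting material, so the ratio could follow either. I chose reagent: an isomer of the target carries what the target carries, so I took its step to consume reagent too.

Over a finished batch c_reagent falls from the charge to the surplus, and I took the mean of those two levels. Dividing each mean by its end ratio gave 97.9 mM on Tuesday's run, 111 mM on Wednesday's and 107 mM on Saturday's, so the warmer run showed no clear shift. Their mean is 105 mM. I call it c_x, the crossover concentration, the reagent level at which isomer forms as fast as target, a selectivity factor in mM. The share of target is then the inverse of one plus c̄/c_x, with c̄ the mean c_reagent while product forms.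

Ochre and grey both start with the whole reagent charge, so I gave both c̄ = 16.1 mM and a share near 86.7%. I placed violet, warmed late, between 79.2% at the full charge and that figure.

Amber is the bracket. A whole portion, 9.20 mM, bounds its share from below at 92.0%. Half a portion bounds it from above at 95.8%. Counting the surplus under the last portion tightened c̄ to 5.06 mM and the share to 95.4%, so I expected amber highest.

The forecast expected of amber “reagent-limited stalls and an unfinished end” and gave grey as best, with ochre 87.2%, amber 86.5%, violet 83% and grey 94.3%, which puts amber below my bracket.

Amber gave 96.2%, the highest and 0.40 percentage points above my bracket, against ochre 88.2%, grey 87.7% and violet 84.3%.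

    starting material ⇌ tautomer (K = 0.700, k = 5.50 × 10⁻⁴ s⁻¹, Ea = 90.0 kJ mol⁻¹, ΔH = −51.0 kJ mol⁻¹)
    reagent + tautomer → target (k = 0.650 M⁻¹ s⁻¹, Ea = 39.0 kJ mol⁻¹)
    starting material + reagent → isomer of the product (k = 0.00420 M⁻¹ s⁻¹, Ea = 68.0 kJ mol⁻¹)
    crystals ⇌ target, rate k4*(cs4 - [target]) while solid is left; crystals form when [target] > cs4 (solubility = 1.60 mM, k = 0.160 s⁻¹)
    (constants at 0 °C)

Just before its last addition, at 2.50 h, amber held reagent at 0.233% of its own charge and isomer at 3.10% of the starting material charged. Read through c_x, amber's end share means c̄ = 4.15 mM, against my 5.06 mM. The neighbour of violet with 2.00 equiv ended with 64.5% of its reagent, so I took its c̄ as 37.8 mM, and c_x gives a share of 73.5%; that flask gave 75.3%.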